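**Strategy.** Ring B is disconnected at C1'–C6' and C4'–C5'. C3'/C5' carry the two oxygens and the prenylated C2'/C6' flank C1', the carbon bonded to benzofuran C2. The arene therefore maps onto a 5-aryl-4,6-diprenylcyclohexane-1,3-dione. One Michael–Claisen operation joins a benzofuran-2-yl enone (C1'–C4' with one prenyl group) to the enolate of methyl 5-methylhex-4-enoate (C5', C6', second prenyl group). This closes the six-membered ring with both prenyl groups and the aryl–furan bond already in place. The precursor is an (E)-α-prenyl-β-(benzofuran-2-yl) methyl ketone carrying the finished ring A (4,6-bis-MOM ethers, 7-(1,1-dimethylallyl)). Dehydrogenation and deprotection follow.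

Key step: step 10

Remark: the target has no stereogenic element (ring B is symmetric about the C1'–C2 bond), so the compound as drawn is achiral and no stereocontrol is needed; "prenyl" = 3-methylbut-2-en-1-yl, and primed numbers refer to ring B.

Step 1
Reactants: 1 2,4,6-trihydroxybenzaldehyde; 2 prenyl bromide (1-bromo-3-methylbut-2-ene)
Product: 3 2,6-dihydroxy-4-[(3-methylbut-2-en-1-yl)oxy]benzaldehyde
Conditions: 2 (1.0 equiv), K2CO3 (1.0 equiv), acetone, 0 °C → rt
Reagents that add atoms: none
Why: Williamson etherification, in which the 4-OH (para to the formyl group, the most acidic and not chelated) should be alkylated on oxygen in preference to the two hydrogen-bonded ortho-hydroxyls when only one equivalent of base and halide is used.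

Step 2
Reactants: 3 2,6-dihydroxy-4-[(3-methylbut-2-en-1-yl)oxy]benzaldehyde; 4 ethyl bromoacetate
Product: 6 ethyl 4-hydroxy-6-[(3-methylbut-2-en-1-yl)oxy]-1-benzofuran-2-carboxylate, via aryloxyacetate ether 5 (not isolated)
Conditions: 4 (1.0 equiv), K2CO3 (2.5 equiv), DMF, rt → 90 °C
Reagents that add atoms: none
Why: Williamson O-alkylation of one of the two equivalent ortho-hydroxyls, then intramolecular aldol condensation of the aryloxyacetate CH2 onto the formyl group and dehydration (Rap–Stoermer-type benzofuran synthesis), which leaves the other ortho-hydroxyl as 4-OH and the prenyl ether at C6.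

Step 3
Reactants: 6 ethyl 4-hydroxy-6-[(3-methylbut-2-en-1-yl)oxy]-1-benzofuran-2-carboxylate
Product: 7 ethyl 4,6-dihydroxy-7-(2-methylbut-3-en-2-yl)-1-benzofuran-2-carboxylate
Conditions: PhNEt2, 175 °C, N2, 1–2 h
Reagents that add atoms: none
Why: Aromatic Claisen rearrangement, in which the [3,3] shift of the 6-O-prenyl group can only use the C6=C7 bond, because delivery to C5 would break the furan sextet and the para carbon C3a is a ring-fusion atom (no para-Claisen–Cope outlet), so the inverted allyl unit (1,1-dimethylallyl) should arrive at C7 and the dienone tautomerise to the 6-phenol.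

Step 4
Reactants: 7 ethyl 4,6-dihydroxy-7-(2-methylbut-3-en-2-yl)-1-benzofuran-2-carboxylate
Product: 8 ethyl 4,6-bis(methoxymethoxy)-7-(2-methylbut-3-en-2-yl)-1-benzofuran-2-carboxylate
Conditions: NaH (2.5 equiv), MOMCl (2.5 equiv), DMF, 0 °C → rt
Reagents that add atoms: chloromethyl methyl ether (MOMCl), COCCl
Why: Williamson-type acetal formation on both phenoxides, the small and very reactive chloromethyl ether reaching even the 6-oxygen next to the tertiary allyl group, while the ester has no enolisable position.

Step 5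
Reactants: 8 ethyl 4,6-bis(methoxymethoxy)-7-(2-methylbut-3-en-2-yl)-1-benzofuran-2-carboxylate
Product: 9 [4,6-bis(methoxymethoxy)-7-(2-methylbut-3-en-2-yl)-1-benzofuran-2-yl]methanol
Conditions: LiAlH4, THF, 0 °C
Reagents that add atoms: none
Why: Hydride reduction of the ester to the primary alcohol, to which MOM acetals, the benzofuran and the isolated terminal alkene are inert.

Step 6
Reactants: 9 [4,6-bis(methoxymethoxy)-7-(2-methylbut-3-en-2-yl)-1-benzofuran-2-yl]methanol
Product: 10 4,6-bis(methoxymethoxy)-7-(2-methylbut-3-en-2-yl)-1-benzofuran-2-carbaldehyde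
Conditions: activated MnO2, CH2Cl2, rt
Reagents that add atoms: none
Why: MnO2 oxidation of a heterobenzylic alcohol, which stops at the aldehyde and leaves acetals and alkene untouched.

Step 7
Reactants: 11 diethyl (2-oxopropyl)phosphonate; 2 prenyl bromide
Product: 12 diethyl (6-methyl-2-oxohept-5-en-3-yl)phosphonate (racemic)
Conditions: NaH (1.0 equiv), THF, 0 °C; 2 (1.0 equiv), 0 °C → rt
Reagents that add atoms: none
Why: C-alkylation of the β-ketophosphonate monoanion at the doubly activated carbon by an allylic bromide, one equivalent of base limiting dialkylation.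

Step 8
Reactants: 12 diethyl (6-methyl-2-oxohept-5-en-3-yl)phosphonate; 10 4,6-bis(methoxymethoxy)-7-(2-methylbut-3-en-2-yl)-1-benzofuran-2-carbaldehyde
Product: 13 (3E)-3-{[4,6-bis(methoxymethoxy)-7-(2-methylbut-3-en-2-yl)-1-benzofuran-2-yl]methylidene}-6-methylhept-5-en-2-one
Conditions: 12 (1.3 equiv), NaH (1.2 equiv), THF, 0 °C; 10, 0 → 50 °C
Reagents that add atoms: none
Why: Horner–Wadsworth–Emmons olefination of a heteroaryl aldehyde with an α-alkyl β-ketophosphonate, expected to favour the (E)-enone (aryl trans to acetyl), while any (Z)-isomer would serve equally in step 10 because the alkene geometry is lost there.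

Step 9
Reactants: 14 2-methylbut-3-en-2-ol; 15 trimethyl orthoacetate
Product: 16 methyl 5-methylhex-4-enoate
Conditions: 15 (excess), EtCO2H (cat.), 110 → 140 °C, MeOH distilled off
Reagents that add atoms: none
Why: Johnson–Claisen orthoester rearrangement, in which the mixed ketene acetal of the tertiary allylic alcohol undergoes a [3,3] shift to the γ,δ-unsaturated ester with the trisubstituted (prenyl-type) double bond.

Step 10
Reactants: 16 methyl 5-methylhex-4-enoate; 13 (3E)-3-{[4,6-bis(methoxymethoxy)-7-(2-methylbut-3-en-2-yl)-1-benzofuran-2-yl]methylidene}-6-methylhept-5-en-2-one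
Product: 18 5-[4,6-bis(methoxymethoxy)-7-(2-methylbut-3-en-2-yl)-1-benzofuran-2-yl]-4,6-bis(3-methylbut-2-en-1-yl)cyclohexane-1,3-dione (meso, all-trans), via Michael adduct keto ester 17 (not isolated)
Conditions: LDA (1.2 equiv), 16 (1.2 equiv), THF, −78 °C; 13, DMPU (4 equiv), −78 → 0 °C; t-BuOK (1.5 equiv), t-BuOH/THF, 0 → 25 °C; aq. HCl to pH 3–4
Reagents that add atoms: none
Why: The lithium enolate of 16 adds through its α-carbon to the β-carbon (C1') of 13, DMPU and warming letting any kinetic 1,2-aldolate revert so that the conjugate adduct 17 accumulates as its ketone enolate, which t-BuOK/t-BuOH equilibrates to the acetyl-methyl enolate that attacks the methyl ester, expels methoxide and is drained irreversibly as the β-diketone enolate. The closest known reaction type is the Michael–Claisen (dimedone-type) annulation of ester or malonate enolates with α,β-unsaturated methyl ketones, whose second stage is the classical alkoxide cyclisation of δ-keto esters to cyclohexane-1,3-diones. Ring B closes in a 6-(enolendo)-exo-trig acylation (C4'–C5') after the intermolecular C1'–C6' bond. C5 is created in the Michael step and C4 and C6 by that step and a protonation, but all three should end under thermodynamic control because C4 and C6 are epimerisable next to carbonyl groups (in 17 before closure and in 18 by enolisation), which places the aryl and both prenyl groups equatorial (all-trans, meso); any other diastereomer is equally usable, since all three centres vanish on aromatisation. The step needs 1,4- before 1,2-addition, secured by the reversibility of the aldolate at the α-branched acetyl group against the irreversible C–C conjugate adduct, and a single Claisen mode, secured because only the methyl enolate can reach the ester through a six-membered ring (the internal enolate would need a four-membered one).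

Step 11
Reactants: 18 5-[4,6-bis(methoxymethoxy)-7-(2-methylbut-3-en-2-yl)-1-benzofuran-2-yl]-4,6-bis(3-methylbut-2-en-1-yl)cyclohexane-1,3-dione
Product: 19 2-[2,6-bis(3-methylbut-2-en-1-yl)-3,5-bis(triethylsilyloxy)cyclohexa-2,4-dien-1-yl]-4,6-bis(methoxymethoxy)-7-(2-methylbut-3-en-2-yl)-1-benzofuran (racemic, 1,6-trans)
Conditions: TESOTf (2.5 equiv), Et3N (4 equiv), CH2Cl2, −78 → 0 °C; pentane/cold aq. NaHCO3 work-up, used crude
Reagents that add atoms: triethylsilyl trifluoromethanesulfonate (TESOTf), CC[Si](CC)(CC)OS(=O)(=O)C(F)(F)F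
Why: Soft enolisation and O-silylation of a cyclic 1,3-dione to its 1,3-bis(silyloxy)diene (the second silylation via the bis(silyloxy)allyl cation and loss of H-4), both modes of enolisation giving the same constitution by symmetry, and any MOM-to-TES exchange on ring A being harmless because step 13 removes both groups.

Step 12
Reactants: 19 2-[2,6-bis(3-methylbut-2-en-1-yl)-3,5-bis(triethylsilyloxy)cyclohexa-2,4-dien-1-yl]-4,6-bis(methoxymethoxy)-7-(2-methylbut-3-en-2-yl)-1-benzofuran
Product: 20 2-[2,6-bis(3-methylbut-2-en-1-yl)-3,5-bis(triethylsilyloxy)phenyl]-4,6-bis(methoxymethoxy)-7-(2-methylbut-3-en-2-yl)-1-benzofuran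
Conditions: DDQ (1.05 equiv), 2,4,6-collidine (2 equiv), CH2Cl2, −40 → 0 °C
Reagents that add atoms: none
Why: DDQ dehydrogenation of a bis(silyloxy)cyclohexadiene, in which hydride abstraction from a ring C–H (the doubly allylic, heterobenzylic H at C1' or the H at C6') gives a siloxy-stabilised arenium ion that loses the neighbouring proton to the aromatic bis-silyl ether, the silyl groups keeping the new resorcinol masked from the oxidant and the two remaining stereocentres being erased.

Step 13
Reactants: 20 2-[2,6-bis(3-methylbut-2-en-1-yl)-3,5-bis(triethylsilyloxy)phenyl]-4,6-bis(methoxymethoxy)-7-(2-methylbut-3-en-2-yl)-1-benzofuran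
Product: 21 2-[3,5-dihydroxy-2,6-bis(3-methylbut-2-en-1-yl)phenyl]-7-(2-methylbut-3-en-2-yl)-1-benzofuran-4,6-diol (target)
Conditions: HCl (1.25 M in MeOH), 0 °C → rt, monitored and stopped at full conversion
Reagents that add atoms: none
Why: Acid-catalysed methanolysis of the aryl triethylsilyl ethers and of the MOM acetals (formaldehyde leaving as dimethoxymethane in the excess methanol), which at room temperature and about 1 M acid should be faster than protonation of the prenyl and 1,1-dimethylallyl double bonds that would lead to chromans or dihydrofurans.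

**Compound list**

1 | 2,4,6-trihydroxybenzaldehyde | O=Cc1c(O)cc(O)cc1O | starting material
2 | prenyl bromide (1-bromo-3-methylbut-2-ene) | CC(C)=CCBr | starting material
3 | 2,6-dihydroxy-4-[(3-methylbut-2-en-1-yl)oxy]benzaldehyde | O=Cc1c(O)cc(OCC=C(C)C)cc1O | intermediate
4 | ethyl bromoacetate | CCOC(=O)CBr | starting material
5 | ethyl 2-{2-formyl-3-hydroxy-5-[(3-methylbut-2-en-1-yl)oxy]phenoxy}acetate | CCOC(=O)COc1cc(OCC=C(C)C)cc(O)c1C=O | intermediate (not isolated)
6 | ethyl 4-hydroxy-6-[(3-methylbut-2-en-1-yl)oxy]-1-benzofuran-2-carboxylate | CCOC(=O)c1cc2c(O)cc(OCC=C(C)C)cc2o1 | intermediate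
7 | ethyl 4,6-dihydroxy-7-(2-methylbut-3-en-2-yl)-1-benzofuran-2-carboxylate | CCOC(=O)c1cc2c(O)cc(O)c(C(C)(C)C=C)c2o1 | intermediate
8 | ethyl 4,6-bis(methoxymethoxy)-7-(2-methylbut-3-en-2-yl)-1-benzofuran-2-carboxylate | CCOC(=O)c1cc2c(OCOC)cc(OCOC)c(C(C)(C)C=C)c2o1 | intermediate
9 | [4,6-bis(methoxymethoxy)-7-(2-methylbut-3-en-2-yl)-1-benzofuran-2-yl]methanol | OCc1cc2c(OCOC)cc(OCOC)c(C(C)(C)C=C)c2o1 | intermediate
10 | 4,6-bis(methoxymethoxy)-7-(2-methylbut-3-en-2-yl)-1-benzofuran-2-carbaldehyde | O=Cc1cc2c(OCOC)cc(OCOC)c(C(C)(C)C=C)c2o1 | intermediate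
11 | diethyl (2-oxopropyl)phosphonate | CCOP(=O)(CC(C)=O)OCC | starting material
12 | diethyl (6-methyl-2-oxohept-5-en-3-yl)phosphonate, racemic | CCOP(=O)(OCC)C(CC=C(C)C)C(C)=O | intermediate
13 | (3E)-3-{[4,6-bis(methoxymethoxy)-7-(2-methylbut-3-en-2-yl)-1-benzofuran-2-yl]methylidene}-6-methylhept-5-en-2-one | CC(=O)/C(CC=C(C)C)=C/c1cc2c(OCOC)cc(OCOC)c(C(C)(C)C=C)c2o1 | intermediate (key-step precursor)
14 | 2-methylbut-3-en-2-ol | C=CC(C)(C)O | starting material
15 | trimethyl orthoacetate | COC(C)(OC)OC | starting material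
16 | methyl 5-methylhex-4-enoate | COC(=O)CCC=C(C)C | intermediate (key-step precursor)
17 | methyl 4-acetyl-3-[4,6-bis(methoxymethoxy)-7-(2-methylbut-3-en-2-yl)-1-benzofuran-2-yl]-7-methyl-2-(3-methylbut-2-en-1-yl)oct-6-enoate, present as its enolate, mixture of diastereomers (configuration not controlled and not needed) | COC(=O)C(CC=C(C)C)C(c1cc2c(OCOC)cc(OCOC)c(C(C)(C)C=C)c2o1)C(CC=C(C)C)C(C)=O | intermediate (not isolated)
18 | 5-[4,6-bis(methoxymethoxy)-7-(2-methylbut-3-en-2-yl)-1-benzofuran-2-yl]-4,6-bis(3-methylbut-2-en-1-yl)cyclohexane-1,3-dione, meso, all-trans (prenyl groups cis to each other, both trans to the aryl group) | O=C1CC(=O)[C@@H](CC=C(C)C)[C@H](c2cc3c(OCOC)cc(OCOC)c(C(C)(C)C=C)c3o2)[C@H]1CC=C(C)C | intermediate (key-step product)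
19 | 2-[2,6-bis(3-methylbut-2-en-1-yl)-3,5-bis(triethylsilyloxy)cyclohexa-2,4-dien-1-yl]-4,6-bis(methoxymethoxy)-7-(2-methylbut-3-en-2-yl)-1-benzofuran, racemic, 1,6-trans (one enantiomer drawn) | CC[Si](CC)(CC)OC1=CC(O[Si](CC)(CC)CC)=C(CC=C(C)C)[C@H](c2cc3c(OCOC)cc(OCOC)c(C(C)(C)C=C)c3o2)[C@H]1CC=C(C)C | intermediate
20 | 2-[2,6-bis(3-methylbut-2-en-1-yl)-3,5-bis(triethylsilyloxy)phenyl]-4,6-bis(methoxymethoxy)-7-(2-methylbut-3-en-2-yl)-1-benzofuran | CC[Si](CC)(CC)Oc1cc(O[Si](CC)(CC)CC)c(CC=C(C)C)c(-c2cc3c(OCOC)cc(OCOC)c(C(C)(C)C=C)c3o2)c1CC=C(C)C | intermediate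
21 | 2-[3,5-dihydroxy-2,6-bis(3-methylbut-2-en-1-yl)phenyl]-7-(2-methylbut-3-en-2-yl)-1-benzofuran-4,6-diol (achiral) | C=CC(C)(C)c1c(O)cc(O)c2cc(-c3c(CC=C(C)C)c(O)cc(O)c3CC=C(C)C)oc12 | target

**Step count.** Total: 13 steps. Longest linear sequence: 11 steps (1–6, 8, 10–13).

**Steps most likely to fail**

Step 10 (Michael–Claisen annulation). The ester enolate may act as a base towards 13 (enolisation at the acetyl methyl group or at the doubly allylic CH2), or the mixture may stall at 1,2-adducts and oligomers, so that the conjugate adduct never builds up. The fallback sets out from 16 and 13 and comes back to the route at 18, with the two bonds made in separate operations and a neutral nucleophile. Ester 16 is converted into its tert-butyldimethylsilyl ketene acetal F1 (LDA, TBSCl, THF–DMPU, −78 °C). F1 is added to 13 in a Mukaiyama–Michael reaction under catalytic TBSOTf (CH2Cl2, −78 °C) to give the silyl enol ether adduct F2. Desilylation (TBAF, AcOH, THF, 0 °C) releases keto ester 17, now isolated, and t-BuOK in t-BuOH/THF closes it to 18 by the same Claisen condensation.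

Step 12 (DDQ dehydrogenation). Hydride may be abstracted from the allylic CH2 of the prenyl group on the diene terminus instead of from the ring, or the quinone may add to the electron-rich diene, leading to side-chain unsaturation or adducts in place of aromatisation. The fallback sets out from 18 and comes back at 21. The dianion of 18 (LDA, 2.2 equiv, THF–DMPU, −78 → 0 °C) is selenenylated at C4 with PhSeCl, anti to the aryl group and therefore syn to H-5, to give the 4-(phenylselanyl) dione F3. Oxidation (H2O2, pyridine, CH2Cl2, 0 °C) and syn-elimination of the selenoxide into the ring, followed by tautomerisation, should give the ring-A-protected resorcinol F4. F4 is converted into 21 under the conditions of step 13.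

Step 3 (Claisen rearrangement). At the temperature required, the prenyl ether may ionise and lose the prenyl group, or the o-(1,1-dimethylallyl)phenol formed may rearrange further or close onto the neighbouring 6-hydroxyl. The fallback sets out from 1 and comes back at 8 without a sigmatropic step. Aldehyde 1 is converted into 2-hydroxy-4,6-bis(methoxymethoxy)benzaldehyde F5 (MOMCl, 2.1 equiv, i-Pr2NEt, CH2Cl2, 0 °C). F5 is iodinated ortho to the free phenol (NIS, DMF, rt) to give 2-hydroxy-3-iodo-4,6-bis(methoxymethoxy)benzaldehyde F6. F6 is annulated with 4 (K2CO3, DMF, 90 °C) to give ethyl 7-iodo-4,6-bis(methoxymethoxy)-1-benzofuran-2-carboxylate F7. F7 is coupled with 3-methylbut-2-enylboronic acid pinacol ester under ligand-controlled, γ-selective (branched) Suzuki–Miyaura conditions (Pd catalyst, bulky biarylphosphine, K3PO4, THF/H2O) to deliver 8.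

**Further compounds**

F1 | step 10 | tert-butyl[(1-methoxy-5-methylhexa-1,4-dien-1-yl)oxy]dimethylsilane (silyl ketene acetal of 16, E/Z mixture) | COC(=CCC=C(C)C)O[Si](C)(C)C(C)(C)C
F2 | step 10 | methyl 3-[4,6-bis(methoxymethoxy)-7-(2-methylbut-3-en-2-yl)-1-benzofuran-2-yl]-4-{1-[(tert-butyldimethylsilyl)oxy]ethylidene}-7-methyl-2-(3-methylbut-2-en-1-yl)oct-6-enoate (mixture of isomers) | COC(=O)C(CC=C(C)C)C(c1cc2c(OCOC)cc(OCOC)c(C(C)(C)C=C)c2o1)C(CC=C(C)C)=C(C)O[Si](C)(C)C(C)(C)C
F3 | step 12 | 5-[4,6-bis(methoxymethoxy)-7-(2-methylbut-3-en-2-yl)-1-benzofuran-2-yl]-4,6-bis(3-methylbut-2-en-1-yl)-4-(phenylselanyl)cyclohexane-1,3-dione (racemic, Se trans to the aryl group) | O=C1CC(=O)[C@]([Se]c2ccccc2)(CC=C(C)C)[C@H](c2cc3c(OCOC)cc(OCOC)c(C(C)(C)C=C)c3o2)[C@H]1CC=C(C)C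
F4 | step 12 | 2-[3,5-dihydroxy-2,6-bis(3-methylbut-2-en-1-yl)phenyl]-4,6-bis(methoxymethoxy)-7-(2-methylbut-3-en-2-yl)-1-benzofuran | Oc1cc(O)c(CC=C(C)C)c(-c2cc3c(OCOC)cc(OCOC)c(C(C)(C)C=C)c3o2)c1CC=C(C)C
F5 | step 3 | 2-hydroxy-4,6-bis(methoxymethoxy)benzaldehyde | O=Cc1c(O)cc(OCOC)cc1OCOC
F6 | step 3 | 2-hydroxy-3-iodo-4,6-bis(methoxymethoxy)benzaldehyde | O=Cc1c(O)c(I)c(OCOC)cc1OCOC
F7 | step 3 | ethyl 7-iodo-4,6-bis(methoxymethoxy)-1-benzofuran-2-carboxylate | CCOC(=O)c1cc2c(OCOC)cc(OCOC)c(I)c2o1
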